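## Retrosynthetic overview

1. Feature: ring A (C4a, C5, C6, C7, C8, C8a) is a hexasubstituted benzene. Its oxygen-bearing carbons C5, C7 and C8a alternate with the carbon-bearing carbons C4a, C6 and C8. A four-carbon vinylketene (C5, C8, C8a, C4a) and a two-carbon ynol ether (C6, C7) together carry exactly this pattern.
2. Ring A is therefore made last, by a Danheiser benzannulation in its photo-Wolff variant. The partners are a prenylated α-diazo ketone on C6 of an (S)-2-aryl-2,3-dihydropyran-4-one (ring C, with C2 already set) and a prenylated TIPS ynol ether. The bonds formed are C8–C8a, C5–C6, C7–C8 and C4a–C5.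
3. The diazo ketone goes back by deacylative diazo transfer to the homoprenyl ketone, and by Negishi acylation to the pyranone-6-carboxylic acid. The acid goes back by a catalytic asymmetric aldol/cyclodehydration (a formal hetero-Diels–Alder reaction) to the chromene aldehyde and the bis-silyl dienol ether of ethyl 2,4-dioxopentanoate.
4. The chromene aldehyde comes from resorcinol by chromanone formation, reduction–dehydration and ortho-formylation. The ynol ether comes from prenyl bromide through the skipped enyne and its ynolate.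
5. Ring order: the pyran ring of the chromene on ring B, then ring C, then ring A. The ring B phenol is carried as a TIPS ether like the C7 oxygen, so one buffered fluoride step ends the route without acid.

Key step: step 12

Assumption: the (S,S)-bisphosphoramide of step 6 is taken to shield the Re face of the silicon-bound aryl aldehyde. If the sense of induction proves opposite, the equally accessible (R,R)-catalyst is used and nothing else changes.

Abbreviation: Ar = 2,2-dimethyl-7-(triisopropylsilyloxy)-2H-chromen-6-yl. Pyranone C6 and C5 become flavanone C8a and C4a.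

## Route

**Step 1**
Reactants: 1 resorcinol; 2 3-methylbut-2-enoic acid
Product: 3 7-hydroxy-2,2-dimethylchroman-4-one
Conditions: P2O5, MeSO3H, 70 °C
Reagents that add atoms: none
Why: Friedel–Crafts acylation at C4 of resorcinol and oxa-Michael closure by the adjacent hydroxyl run in one pot in this medium, which is the standard entry to 7-hydroxy-2,2-dimethylchromanones.

**Step 2**
Reactants: 3 7-hydroxy-2,2-dimethylchroman-4-one
Product: 5 2,2-dimethyl-2H-chromen-7-ol, via 2,2-dimethylchromane-4,7-diol 4 (not isolated)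
Conditions: LiAlH4, THF, 0 °C to reflux; then 2 M HCl, rt
Reagents that add atoms: none
Why: Hydride reduction gives the benzylic alcohol, which loses water on acidification because the cation at C4 is stabilised by the para oxygen on C7 (reduction–dehydration sequence).

**Step 3**
Reactants: 5 2,2-dimethyl-2H-chromen-7-ol
Product: 6 7-hydroxy-2,2-dimethyl-2H-chromene-6-carbaldehyde
Conditions: MgCl2, Et3N, (CH2O)n, MeCN, reflux; dilute HCl work-up
Reagents that add atoms: paraformaldehyde (as formaldehyde), C=O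
Why: Casnati–Skattebøl ortho-formylation through the magnesium phenoxide should place the formyl group on C6, the open ortho carbon that is also para to O1, rather than on C8 between two oxygens, and it leaves the chromene alkene alone.

**Step 4**
Reactants: 6 7-hydroxy-2,2-dimethyl-2H-chromene-6-carbaldehyde
Product: 7 2,2-dimethyl-7-(triisopropylsilyloxy)-2H-chromene-6-carbaldehyde
Conditions: TIPSOTf, 2,6-lutidine, CH2Cl2, 0 °C
Reagents that add atoms: triisopropylsilyl triflate, CC(C)[Si](C(C)C)(C(C)C)OS(=O)(=O)C(F)(F)F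
Why: The silyl triflate overcomes the salicylaldehyde hydrogen bond, and the non-chelating aryl TIPS ether should survive amide base, organozinc and catalytic acid and later leave together with the C7 silyl ether (O-silylation).

**Step 5**
Reactants: 8 ethyl 2,4-dioxopentanoate
Product: 9 ethyl (2Z)-2,4-bis(trimethylsilyloxy)penta-2,4-dienoate
Conditions: TMSOTf (2.2 equiv), Et3N, Et2O, 0 °C to rt
Reagents that add atoms: trimethylsilyl triflate, C[Si](C)(C)OS(=O)(=O)C(F)(F)F
Why: Twofold soft enolisation and O-silylation of a 1,3-dicarbonyl compound gives the 1,3-bis(silyloxy)diene, whose enol ether geometry is lost again in step 6.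

**Step 6**
Reactants: 7 2,2-dimethyl-7-(triisopropylsilyloxy)-2H-chromene-6-carbaldehyde; 9 ethyl (2Z)-2,4-bis(trimethylsilyloxy)penta-2,4-dienoate
Product: 11 ethyl (2S)-2-Ar-4-oxo-3,4-dihydro-2H-pyran-6-carboxylate, via (6S)-hydroxy diketo ester 10 (not isolated)
Conditions: SiCl4 (1.2 equiv), (S,S)-bisphosphoramide (two N,N'-dimethyl-1,1'-binaphthyl-2,2'-diamine phosphoramide units on an N,N'-dimethylpentane-1,5-diamine tether, 5 mol %), iPr2NEt (10 mol %), CH2Cl2, −78 °C; aq NaHCO3; then TFA (0.1 equiv), CH2Cl2, 0 °C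
Reagents that add atoms: none
Why: In this Lewis-base-activated SiCl4 Mukaiyama aldol addition of a 1,3-dicarbonyl-derived silyl dienol ether through its terminal carbon, the cationic chiral silicon complex is electrophilic enough for an electron-rich aldehyde and an ester-deactivated diene, it shields the Re face so that the C2–C3 bond forms on the Si face and sets (S), and catalytic acid then closes O1–C6 by hemiketalisation and dehydration (formal hetero-Diels–Alder reaction).

**Step 7**
Reactants: 11 ethyl (2S)-2-Ar-4-oxo-3,4-dihydro-2H-pyran-6-carboxylate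
Product: 13 (2S)-2-Ar-4-oxo-3,4-dihydro-2H-pyran-6-carboxylic acid, via trimethylstannyl ester 12 (not isolated)
Conditions: Me3SnOH, ClCH2CH2Cl, 60 °C; cold dilute HCl wash
Reagents that add atoms: trimethyltin hydroxide, C[Sn](C)(C)O
Why: Trimethyltin hydroxide cleaves the activated ester under essentially neutral conditions, so neither deprotonation at C3 with expulsion of O1 (loss of C2 configuration) nor cleavage of the aryl silyl ether should compete.

**Step 8**
Reactants: 13 (2S)-2-Ar-4-oxo-3,4-dihydro-2H-pyran-6-carboxylic acid; 14 5-bromo-2-methylpent-2-ene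
Product: 17 (2S)-2-Ar-6-(5-methylhex-4-enoyl)-2,3-dihydro-4H-pyran-4-one, via acid chloride 15 (not isolated), via homoprenylzinc bromide 16 (not isolated)
Conditions: 13: 1-chloro-N,N,2-trimethylprop-1-en-1-amine, CH2Cl2, 0 °C; 14: Zn, LiCl, THF, 40 °C; combine, Pd(PPh3)4 (5 mol %), THF, 0 °C to rt
Reagents that add atoms: none
Why: In this Negishi acylation the neutral chloroenamine makes the acid chloride without HCl, and the alkylzinc halide hands its group only to the acylpalladium species, so the C4 ketone and the enedione alkene stay untouched.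

**Step 9**
Reactants: 17 (2S)-2-Ar-6-(5-methylhex-4-enoyl)-2,3-dihydro-4H-pyran-4-one
Product: 20 (2S)-2-Ar-6-(2-diazo-5-methylhex-4-enoyl)-2,3-dihydro-4H-pyran-4-one, via lithium enolate 18 (not isolated), via trifluoroacetyl ketone 19 (not isolated)
Conditions: LiHMDS (1.05 equiv), THF, −78 °C; CF3CO2CH2CF3, −78 °C; cold dilute HCl; then MsN3, Et3N, H2O (1 equiv), MeCN, rt
Reagents that add atoms: methanesulfonyl azide, CS(=O)(=O)N=[N+]=[N-]
Why: In this detrifluoroacetylative diazo transfer, the standard access to α'-diazo enones, the side-chain CH2 next to the ordinary ketone is more acidic than C3–H2 of the vinylogous ester, so kinetic enolisation, trifluoroacetylation and azide transfer with loss of the trifluoroacetyl group should all occur there.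

**Step 10**
Reactants: 21 1-bromo-3-methylbut-2-ene; 22 ethynylmagnesium bromide
Product: 23 5-methylhex-4-en-1-yne
Conditions: CuCl (5 mol %), THF, 0 to 40 °C
Reagents that add atoms: none
Why: Copper-catalysed SN2 coupling of an alkynyl Grignard reagent with a primary allylic bromide should give the linear skipped enyne.

**Step 11**
Reactants: 23 5-methylhex-4-en-1-yne
Product: 26 triisopropyl[(5-methylhex-4-en-1-yn-1-yl)oxy]silane, via lithium acetylide 24 (not isolated), via lithium ynolate 25 (not isolated)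
Conditions: n-BuLi, THF, −78 °C; t-BuOOLi (from t-BuOOH, LiHMDS), −78 to 0 °C; TIPSOTf, −78 to 0 °C
Reagents that add atoms: tert-butyl hydroperoxide, CC(C)(C)OO; triisopropylsilyl triflate, CC(C)[Si](C(C)C)(C(C)C)OS(=O)(=O)C(F)(F)F
Why: Oxygen transfer from lithium tert-butyl peroxide to the acetylide gives the ynolate, which the bulky silyl triflate traps on oxygen (acetylide oxidation route to siloxyalkynes), and neither reagent touches the trisubstituted alkene.

**Step 12**
Reactants: 20 (2S)-2-Ar-6-(2-diazo-5-methylhex-4-enoyl)-2,3-dihydro-4H-pyran-4-one; 26 triisopropyl[(5-methylhex-4-en-1-yn-1-yl)oxy]silane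
Product: 31 (2S)-2-Ar-5-hydroxy-6,8-bis(3-methylbut-2-enyl)-7-(triisopropylsilyloxy)chroman-4-one, via vinylketene 27 (not isolated), via vinylcyclobutenone 28 (not isolated), via dienylketene 29 (not isolated), via cyclohexadienone 30 (not isolated)
Conditions: 26 (2 equiv), degassed toluene, 405 nm LED, rt, until N2 evolution ends; then 90 °C in the dark
Reagents that add atoms: none
Why: Excitation of the long-wavelength band of the diazo ketone at 405 nm, where neither the photochromic 2,2-dimethylchromene nor the product flavanone absorbs, releases N2 while pyranone C6 shifts to the diazo carbon (Wolff rearrangement, C8–C8a) to give vinylketene 27. The prenyl-bearing, nucleophilic carbon of 26 then bonds to the ketene carbonyl carbon (C5–C6) and the silyloxy carbon closes onto the prenylated ketene carbon (C7–C8), so the polarity of the ynol ether alone puts OTIPS on C7 and the alkyne prenyl on C6 in cyclobutenone 28. Heating opens 28 by reversible 4π cleavage of its C5–C8 bond to dienylketene 29, ring A closes by 6π electrocyclisation of C5 onto C4a, and dienone 30 enolises at once because its C4a–H lies between two carbonyls, leaving the C5 phenol chelated to the C4 ketone. The closest known reaction type is the Danheiser benzannulation of α'-diazo enones with siloxyalkynes, applied here with a cyclic β-acyl enol ether as the vinyl unit. No lasting stereocentre is created (the quaternary carbon of 28 and C4a of 30 vanish on aromatisation) and C2 is a spectator under these neutral conditions. The step needs vinyl migration to outrun a 1,2-hydrogen shift from the allylic CH2 on the diazo carbon, which direct singlet excitation and the high migratory aptitude of an sp2 carbon favour, and it needs the alkyne to trap the ketene before the product phenol does, which the excess of 26 and the chelated, flanked C5–OH should secure.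

**Step 13**
Reactants: 31 (2S)-2-Ar-5-hydroxy-6,8-bis(3-methylbut-2-enyl)-7-(triisopropylsilyloxy)chroman-4-one
Product: 32 euchrenone a3
Conditions: TBAF, AcOH (1:1), THF, 0 °C
Reagents that add atoms: none
Why: Fluoride cleaves both aryl silyl ethers while the acetic acid buffer keeps the phenols protonated, so both the retro-oxa-Michael opening that racemises flavanones and the acid-induced cyclisation of ortho-prenylphenols are avoided (buffered desilylation).

## Compound list

1 | resorcinol | Oc1cccc(O)c1 | starting material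
2 | 3-methylbut-2-enoic acid | CC(C)=CC(=O)O | starting material
3 | 7-hydroxy-2,2-dimethylchroman-4-one | CC1(C)CC(=O)c2ccc(O)cc2O1 | intermediate
4 | 2,2-dimethylchromane-4,7-diol (racemic) | CC1(C)CC(O)c2ccc(O)cc2O1 | intermediate
5 | 2,2-dimethyl-2H-chromen-7-ol | CC1(C)C=Cc2ccc(O)cc2O1 | intermediate
6 | 7-hydroxy-2,2-dimethyl-2H-chromene-6-carbaldehyde | CC1(C)C=Cc2cc(C=O)c(O)cc2O1 | intermediate
7 | 2,2-dimethyl-7-(triisopropylsilyloxy)-2H-chromene-6-carbaldehyde | CC1(C)C=Cc2cc(C=O)c(O[Si](C(C)C)(C(C)C)C(C)C)cc2O1 | intermediate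
8 | ethyl 2,4-dioxopentanoate | CCOC(=O)C(=O)CC(C)=O | starting material
9 | ethyl (2Z)-2,4-bis(trimethylsilyloxy)penta-2,4-dienoate | C=C(O[Si](C)(C)C)/C=C(\O[Si](C)(C)C)C(=O)OCC | intermediate
10 | ethyl (6S)-6-Ar-6-hydroxy-2,4-dioxohexanoate | CCOC(=O)C(=O)CC(=O)C[C@H](O)c1cc2c(cc1O[Si](C(C)C)(C(C)C)C(C)C)OC(C)(C)C=C2 | intermediate
11 | ethyl (2S)-2-Ar-4-oxo-3,4-dihydro-2H-pyran-6-carboxylate | CCOC(=O)C1=CC(=O)C[C@@H](c2cc3c(cc2O[Si](C(C)C)(C(C)C)C(C)C)OC(C)(C)C=C3)O1 | intermediate
12 | trimethylstannyl (2S)-2-Ar-4-oxo-3,4-dihydro-2H-pyran-6-carboxylate | C[Sn](C)(C)OC(=O)C1=CC(=O)C[C@@H](c2cc3c(cc2O[Si](C(C)C)(C(C)C)C(C)C)OC(C)(C)C=C3)O1 | intermediate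
13 | (2S)-2-Ar-4-oxo-3,4-dihydro-2H-pyran-6-carboxylic acid | OC(=O)C1=CC(=O)C[C@@H](c2cc3c(cc2O[Si](C(C)C)(C(C)C)C(C)C)OC(C)(C)C=C3)O1 | intermediate
14 | 5-bromo-2-methylpent-2-ene | CC(C)=CCCBr | starting material
15 | (2S)-2-Ar-4-oxo-3,4-dihydro-2H-pyran-6-carbonyl chloride | ClC(=O)C1=CC(=O)C[C@@H](c2cc3c(cc2O[Si](C(C)C)(C(C)C)C(C)C)OC(C)(C)C=C3)O1 | intermediate
16 | (4-methylpent-3-enyl)zinc bromide | CC(C)=CCC[Zn]Br | intermediate
17 | (2S)-2-Ar-6-(5-methylhex-4-enoyl)-2,3-dihydro-4H-pyran-4-one | CC(C)=CCCC(=O)C1=CC(=O)C[C@@H](c2cc3c(cc2O[Si](C(C)C)(C(C)C)C(C)C)OC(C)(C)C=C3)O1 | intermediate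
18 | lithium enolate of 17 (side-chain enolate) | [Li+].CC(C)=CCC=C([O-])C1=CC(=O)C[C@@H](c2cc3c(cc2O[Si](C(C)C)(C(C)C)C(C)C)OC(C)(C)C=C3)O1 | intermediate
19 | (2S)-2-Ar-6-[5-methyl-2-(trifluoroacetyl)hex-4-enoyl]-2,3-dihydro-4H-pyran-4-one (epimers and enol at the side-chain carbon) | CC(C)=CCC(C(=O)C(F)(F)F)C(=O)C1=CC(=O)C[C@@H](c2cc3c(cc2O[Si](C(C)C)(C(C)C)C(C)C)OC(C)(C)C=C3)O1 | intermediate
20 | (2S)-2-Ar-6-(2-diazo-5-methylhex-4-enoyl)-2,3-dihydro-4H-pyran-4-one | CC(C)=CCC(=[N+]=[N-])C(=O)C1=CC(=O)C[C@@H](c2cc3c(cc2O[Si](C(C)C)(C(C)C)C(C)C)OC(C)(C)C=C3)O1 | intermediate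
21 | 1-bromo-3-methylbut-2-ene | CC(C)=CCBr | starting material
22 | ethynylmagnesium bromide | C#C[Mg]Br | starting material
23 | 5-methylhex-4-en-1-yne | CC(C)=CCC#C | intermediate
24 | (5-methylhex-4-en-1-ynyl)lithium | CC(C)=CCC#C[Li] | intermediate
25 | lithium 5-methylhex-4-en-1-yn-1-olate | CC(C)=CCC#C[O-].[Li+] | intermediate
26 | triisopropyl[(5-methylhex-4-en-1-yn-1-yl)oxy]silane | CC(C)=CCC#CO[Si](C(C)C)(C(C)C)C(C)C | intermediate
27 | vinylketene: (2S)-2-Ar-6-(5-methyl-1-oxohexa-1,4-dien-2-yl)-2,3-dihydro-4H-pyran-4-one | CC(C)=CCC(=C=O)C1=CC(=O)C[C@@H](c2cc3c(cc2O[Si](C(C)C)(C(C)C)C(C)C)OC(C)(C)C=C3)O1 | intermediate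
28 | vinylcyclobutenone: 2,4-diprenyl-3-(triisopropylsilyloxy)cyclobut-2-enone bearing the (2S)-2-Ar-4-oxo-dihydropyran-6-yl group on C4 (both C4 epimers) | CC(C)=CCC1=C(O[Si](C(C)C)(C(C)C)C(C)C)C(CC=C(C)C)(C1=O)C2=CC(=O)C[C@@H](c3cc4c(cc3O[Si](C(C)C)(C(C)C)C(C)C)OC(C)(C)C=C4)O2 | intermediate
29 | dienylketene (ketene carbon cis to the pyranone) | CC(C)=CCC(=C=O)/C(O[Si](C(C)C)(C(C)C)C(C)C)=C(/CC=C(C)C)C1=CC(=O)C[C@@H](c2cc3c(cc2O[Si](C(C)C)(C(C)C)C(C)C)OC(C)(C)C=C3)O1 | intermediate
30 | cyclohexadienone, the C4a–H keto tautomer of 31 (both C4a epimers) | CC(C)=CCC1=C(O[Si](C(C)C)(C(C)C)C(C)C)C(CC=C(C)C)=C2O[C@H](c3cc4c(cc3O[Si](C(C)C)(C(C)C)C(C)C)OC(C)(C)C=C4)CC(=O)C2C1=O | intermediate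
31 | (2S)-2-Ar-5-hydroxy-6,8-bis(3-methylbut-2-enyl)-7-(triisopropylsilyloxy)chroman-4-one | CC(C)=CCc1c(O[Si](C(C)C)(C(C)C)C(C)C)c(CC=C(C)C)c2c(c1O)C(=O)C[C@@H](c1cc3c(cc1O[Si](C(C)C)(C(C)C)C(C)C)OC(C)(C)C=C3)O2 | intermediate
32 | euchrenone a3, (2S)-5,7-dihydroxy-2-(7-hydroxy-2,2-dimethyl-2H-chromen-6-yl)-6,8-bis(3-methylbut-2-enyl)chroman-4-one | CC(C)=CCc1c(O)c(CC=C(C)C)c2c(c1O)C(=O)C[C@@H](c1cc3c(cc1O)OC(C)(C)C=C3)O2 | target

## Step count and risks

Total step count: 13.

Longest linear sequence: 10 steps from resorcinol (steps 1–4, 6–9, 12, 13).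

**Risk 1, step 12.**
- After loss of N2, a 1,2-hydrogen shift from the allylic CH2 may outrun vinyl migration.
- The electron-poor vinylketene may dimerise or close on itself before the alkyne traps it.
- The crowded cyclobutenone may resist thermal opening.

Fallback, from 6 and 21 back to 32: ring A is taken from the aromatic pool instead of being built. Commercial 2,4,6-trihydroxyacetophenone is C-prenylated twice with 21 (KOH, H2O, 0 °C) to 2,4,6-trihydroxy-3,5-bis(3-methylbut-2-enyl)acetophenone F1. MOMCl and iPr2NEt mask the two non-chelated hydroxyls to give the bis-MOM acetophenone F2. Aldehyde 6 is converted in the same way to 7-(methoxymethoxy)-2,2-dimethyl-2H-chromene-6-carbaldehyde F3. Claisen–Schmidt condensation of F2 with F3 (KOH, EtOH, rt) should give the (E)-chalcone F4. NaOAc in refluxing EtOH closes ring C by oxa-Michael addition to the racemic tris-MOM flavanone F5. HCl in MeOH then removes the acetals to give the racemic flavanone F6. Preparative HPLC on a chiral stationary phase delivers 32. The antipode can be re-equilibrated with base through the chalcone and separated again.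

**Risk 2, step 6.**
- C–C bond formation between the ester-deactivated diene and the hindered, electron-rich aldehyde may be slow.
- The ortho silyloxy group may erode facial selectivity.
- The benzylic C2–O bond may ionise during the acid step.

Fallback, from 7 back to 11: the stereocentre is set by reagent control and the dicarbonyl chain is added afterwards. Asymmetric allylboration of 7 with (−)-B-allyldiisopinocampheylborane (Et2O, −78 °C; NaOH, H2O2) should give (1S)-1-Ar-but-3-en-1-ol F7. TESCl and imidazole give the triethylsilyl ether F8. Wacker oxidation of the terminal alkene (PdCl2, Cu(OAc)2, O2, DMA/H2O) gives (4S)-4-Ar-4-(triethylsilyloxy)butan-2-one F9. Kinetic enolisation at the methyl group (LiHMDS, THF, −78 °C) and Claisen condensation with diethyl oxalate give ethyl (6S)-6-Ar-2,4-dioxo-6-(triethylsilyloxy)hexanoate F10. PPTS in EtOH, followed by catalytic TFA in CH2Cl2, removes the silyl group and cyclodehydrates to 11.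

**Risk 3, step 9.**
- Deprotonation at C3 may compete with side-chain enolisation.
- That deprotonation would be followed by expulsion of O1, ring opening and erosion of the C2 configuration.
- The amide base may also attack the enedione.

Fallback, from 13 (through 15) and 14 back to 19: the activated 1,3-diketone is assembled by C-acylation, so no strong base meets the chiral pyranone and ketone 17 is bypassed. Bromide 14 and Mg in THF give (4-methylpent-3-enyl)magnesium bromide F11. Addition of F11 to ethyl trifluoroacetate at −78 °C stops at 1,1,1-trifluoro-6-methylhept-5-en-2-one F12. Soft enolisation of F12 (MgBr2·OEt2, iPr2NEt, CH2Cl2, 0 °C) in the presence of acid chloride 15, made from 13 as in step 8, should give 19. Compound 19 then enters the second half of step 9 (MsN3, Et3N, H2O, MeCN) to give 20.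

## Further compounds

F1 | step 12 | 1-[2,4,6-trihydroxy-3,5-bis(3-methylbut-2-enyl)phenyl]ethanone | CC(=O)c1c(O)c(CC=C(C)C)c(O)c(CC=C(C)C)c1O
F2 | step 12 | 1-[2-hydroxy-4,6-bis(methoxymethoxy)-3,5-bis(3-methylbut-2-enyl)phenyl]ethanone | CC(=O)c1c(O)c(CC=C(C)C)c(OCOC)c(CC=C(C)C)c1OCOC
F3 | step 12 | 7-(methoxymethoxy)-2,2-dimethyl-2H-chromene-6-carbaldehyde | CC1(C)C=Cc2cc(C=O)c(OCOC)cc2O1
F4 | step 12 | (E)-1-[2-hydroxy-4,6-bis(methoxymethoxy)-3,5-bis(3-methylbut-2-enyl)phenyl]-3-[7-(methoxymethoxy)-2,2-dimethyl-2H-chromen-6-yl]prop-2-en-1-one | COCOc1cc2c(cc1/C=C/C(=O)c1c(O)c(CC=C(C)C)c(OCOC)c(CC=C(C)C)c1OCOC)C=CC(C)(C)O2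
F5 | step 12 | racemic 5,7-bis(methoxymethoxy)-2-[7-(methoxymethoxy)-2,2-dimethyl-2H-chromen-6-yl]-6,8-bis(3-methylbut-2-enyl)chroman-4-one | CC(C)=CCc1c(OCOC)c(CC=C(C)C)c2c(c1OCOC)C(=O)CC(c1cc3c(cc1OCOC)OC(C)(C)C=C3)O2
F6 | step 12 | racemic 5,7-dihydroxy-2-(7-hydroxy-2,2-dimethyl-2H-chromen-6-yl)-6,8-bis(3-methylbut-2-enyl)chroman-4-one | CC(C)=CCc1c(O)c(CC=C(C)C)c2c(c1O)C(=O)CC(c1cc3c(cc1O)OC(C)(C)C=C3)O2
F7 | step 6 | (1S)-1-Ar-but-3-en-1-ol | C=CC[C@H](O)c1cc2c(cc1O[Si](C(C)C)(C(C)C)C(C)C)OC(C)(C)C=C2
F8 | step 6 | (1S)-1-Ar-1-(triethylsilyloxy)but-3-ene | C=CC[C@H](O[Si](CC)(CC)CC)c1cc2c(cc1O[Si](C(C)C)(C(C)C)C(C)C)OC(C)(C)C=C2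
F9 | step 6 | (4S)-4-Ar-4-(triethylsilyloxy)butan-2-one | CC(=O)C[C@H](O[Si](CC)(CC)CC)c1cc2c(cc1O[Si](C(C)C)(C(C)C)C(C)C)OC(C)(C)C=C2
F10 | step 6 | ethyl (6S)-6-Ar-2,4-dioxo-6-(triethylsilyloxy)hexanoate | CCOC(=O)C(=O)CC(=O)C[C@H](O[Si](CC)(CC)CC)c1cc2c(cc1O[Si](C(C)C)(C(C)C)C(C)C)OC(C)(C)C=C2
F11 | step 9 | (4-methylpent-3-enyl)magnesium bromide | CC(C)=CCC[Mg]Br
F12 | step 9 | 1,1,1-trifluoro-6-methylhept-5-en-2-one | CC(C)=CCCC(=O)C(F)(F)F
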